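**Plan**

- Retrosynthesis: the three O-acetyl groups are cut first, then the bond between C8 of the benzopyranone A-ring and the benzylic CH(CH3) carbon, which leads back to isorhamnetin and acetosyringone.
- Forward: isorhamnetin is peracetylated and the 7-O-acetate alone is removed again, so that the 7-OH is the only free hydroxyl of the flavonol. Acetosyringone is reduced to the racemic carbinol.
- The two fragments are joined by a biomimetic, enantioconvergent Friedel–Crafts 1,6-addition: the racemic carbinol collapses in the flask to an achiral p-quinone methide, which C8 attacks under a chiral phosphoric acid.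
- Enabling features: the free OH of the syringyl ring para to the benzylic carbon allows quinone methide formation. C8 of the A-ring lies ortho to the free 7-OH and next to the ring oxygen O1, whereas C6 is flanked by the 5-acetoxy group.
- No ring is formed; all four rings come from the two starting materials. The single stereocentre (R) is set by the catalyst in the joining step, and a final methanolysis removes the acetates.

Key step: step 4

Assumption: the sense of induction of the phosphoric acid cannot be predicted with confidence. The catalyst enantiomer that gives the drawn adduct is chosen by trial.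

**Route**

Step 1
Reactants: 1 isorhamnetin
Product: 2 isorhamnetin 3,5,7,4'-tetraacetate
Conditions: Ac2O (excess), pyridine, DMAP (cat.), rt → 60 °C
Reagents that add atoms: acetic anhydride, CC(=O)OC(C)=O
Why: Exhaustive O-acetylation of the phenols and the 3-enol under nucleophilic catalysis, where DMAP and warming should also acylate the chelated 5-OH.

Step 2
Reactants: 2 isorhamnetin 3,5,7,4'-tetraacetate
Product: 3 isorhamnetin 3,5,4'-triacetate (7-OH free)
Conditions: PhSH (1.5 equiv), imidazole (0.3 equiv), NMP, 0 °C → rt
Reagents that add atoms: none
Why: Chemoselective thiolysis (acyl transfer to thiophenolate) should remove only the 7-O-acetate, because the 7-oxygen is para to the ring carbon that carries the C4 carbonyl and is therefore the best phenoxide leaving group, a known selective 7-O-deacylation of peracylated flavonoids.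

Step 3
Reactants: 4 acetosyringone
Product: 5 rac-1-(4-hydroxy-3,5-dimethoxyphenyl)ethanol
Conditions: NaBH4 (excess), EtOH/THF, 0 °C → rt; sat. aq. NH4Cl to pH ≈ 7, no acid; used without prolonged storage
Reagents that add atoms: none
Why: Borohydride reduction of an aryl methyl ketone, where the new carbinol centre is left racemic on purpose because it is erased at the quinone methide stage of step 4.

Step 4
Reactants: 3 isorhamnetin 3,5,4'-triacetate (7-OH free); 5 rac-1-(4-hydroxy-3,5-dimethoxyphenyl)ethanol
Product: 7 8-[(1R)-1-(4-hydroxy-3,5-dimethoxyphenyl)ethyl]isorhamnetin 3,5,4'-triacetate, via 4-ethylidene-2,6-dimethoxycyclohexa-2,5-dien-1-one 6 (not isolated)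
Conditions: TRIP (10 mol %, whichever enantiomer leads to (R)-7), 4 Å MS, CH2Cl2, 0 °C → rt; 5 (1.5 equiv) added slowly by syringe pump
Reagents that add atoms: none
Why: Proposed new method: the chiral phosphoric acid dehydrates racemic 5 to the planar, achiral p-quinone methide 6 (possible only because the syringyl ring has a free OH para to the benzylic carbon), binds its carbonyl through P–OH···O=C and accepts a hydrogen bond from the 7-OH of 3, so that C8 adds to the exocyclic carbon in a 1,6-conjugate addition and rearomatisation of both rings gives 7. The closest known reaction type is the chiral-phosphoric-acid-catalysed enantioselective Friedel–Crafts 1,6-addition of naphthols, electron-rich phenols and indoles to p-quinone methides generated in situ from p-hydroxybenzyl alcohols; new here are the unhindered, enolisable methyl-substituted quinone methide and a 7-hydroxychromone as the arene. No ring is closed. The one new stereocentre is set by the catalyst, whose 3,3'-aryl walls must tell the methyl group from the hydrogen on the reacting carbon in the doubly hydrogen-bonded transition state; both enantiomers of 5 and the 4-vinylphenol tautomer of 6 funnel through the same achiral 6, so the step is enantioconvergent, and the symmetric 3,5-dimethoxy pattern gives 6 no E/Z isomers, so only facial selectivity is at stake. Site selectivity for C8 over C6 is needed and is secured by 3: the 7-OH is the only free hydroxyl, C6 is flanked by the 5-acetoxy group while C8 is not, and the C7–C8 bond of a 7-hydroxychromone has the higher double-bond character (the position where such phenols take Mannich, formylation and Claisen chemistry). C- over O-alkylation is secured by reversibility, since a 7-O-benzylic ether re-ionises under the acid whereas the C–C bond should not at this temperature.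

Step 5
Reactants: 7 8-[(1R)-1-(4-hydroxy-3,5-dimethoxyphenyl)ethyl]isorhamnetin 3,5,4'-triacetate
Product: 8 8-[(1R)-1-(4-hydroxy-3,5-dimethoxyphenyl)ethyl]isorhamnetin (target)
Conditions: K2CO3 (cat.), degassed MeOH/THF, 0 °C → rt, Ar; then dil. AcOH to pH 5
Reagents that add atoms: none
Why: Base-catalysed transesterification (methanolysis) of the three aryl and enol acetates should free the phenols under oxygen-free conditions, while the diarylmethine stereocentre has neither an acidic hydrogen nor a leaving group and should be untouched.

**Compound list**

1 | isorhamnetin (3,5,7-trihydroxy-2-(4-hydroxy-3-methoxyphenyl)-4H-chromen-4-one) | COc1cc(-c2oc3cc(O)cc(O)c3c(=O)c2O)ccc1O | starting material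
2 | isorhamnetin 3,5,7,4'-tetraacetate | COc1cc(-c2oc3cc(OC(C)=O)cc(OC(C)=O)c3c(=O)c2OC(C)=O)ccc1OC(C)=O | intermediate
3 | isorhamnetin 3,5,4'-triacetate (7-OH free) | COc1cc(-c2oc3cc(O)cc(OC(C)=O)c3c(=O)c2OC(C)=O)ccc1OC(C)=O | intermediate
4 | acetosyringone (1-(4-hydroxy-3,5-dimethoxyphenyl)ethanone) | CC(=O)c1cc(OC)c(O)c(OC)c1 | starting material
5 | rac-1-(4-hydroxy-3,5-dimethoxyphenyl)ethanol | CC(O)c1cc(OC)c(O)c(OC)c1 | intermediate
6 | 4-ethylidene-2,6-dimethoxycyclohexa-2,5-dien-1-one (p-quinone methide, not isolated) | CC=C1C=C(OC)C(=O)C(OC)=C1 | intermediate
7 | 8-[(1R)-1-(4-hydroxy-3,5-dimethoxyphenyl)ethyl]isorhamnetin 3,5,4'-triacetate | COc1cc(-c2oc3c([C@H](C)c4cc(OC)c(O)c(OC)c4)c(O)cc(OC(C)=O)c3c(=O)c2OC(C)=O)ccc1OC(C)=O | intermediate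
8 | 3,5,7-trihydroxy-2-(4-hydroxy-3-methoxyphenyl)-8-[(1R)-1-(4-hydroxy-3,5-dimethoxyphenyl)ethyl]-4H-chromen-4-one | COc1cc(-c2oc3c([C@H](C)c4cc(OC)c(O)c(OC)c4)c(O)cc(O)c3c(=O)c2O)ccc1O | target

**Count**

Total steps: 5. Longest linear sequence: 4 steps (1 → 2 → 3 → 7 → 8).

**Steps most likely to fail**

Step 4. Two processes may defeat it: poor facial discrimination between the methyl group and the hydrogen on the reacting carbon, and self-condensation of the quinone methide and its vinylphenol tautomer outrunning arylation by the only moderately nucleophilic A-ring. The fallback sets out from 3 and 5 and uses known chemistry. The two are condensed without a chiral catalyst by ordinary Brønsted-acid Friedel–Crafts benzylation (TsOH cat. in HFIP/CH2Cl2, rt), where the same substrate features direct attack to C8, to give racemic 8-[1-(4-hydroxy-3,5-dimethoxyphenyl)ethyl]isorhamnetin 3,5,4'-triacetate F1. The racemate is resolved by preparative chromatography on a chiral stationary phase (polysaccharide carbamate, SFC). The (R)-enantiomer is 7, where the route is rejoined; the (S)-enantiomer of the triacetate F2 is set aside. The configuration of the fractions would have to be assigned, for example by ECD against calculation.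

Step 2. The process at risk is loss of a second acetate (4'-O) before the 7-O-acetate is fully consumed. The fallback sets out from 1 and reverses the order of protection. The most acidic hydroxyl is benzylated first (BnBr 1.0 equiv, K2CO3 1.0 equiv, DMF, 0 °C → rt) to give 7-O-benzylisorhamnetin F3. Acetylation (Ac2O, pyridine, DMAP) gives 7-O-benzylisorhamnetin 3,5,4'-triacetate F4. Hydrogenolysis (H2 1 atm, Pd/C, EtOAc), which leaves aryl acetates and the pyranone intact, returns to the route at 3.

Step 5. The process at risk is autoxidation of the polyphenolic flavonol as its phenoxide in basic methanol, or incomplete cleavage that leaves mixed partial acetates. The fallback sets out from 7 and replaces base solvolysis by biocatalysis at neutral pH: a hydrolase (immobilised lipase or esterase) with 1-butanol in THF/MTBE at 30–40 °C transfers the acetyl groups to butanol and returns to the route at 8. No new compound is made on the way.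

**Further compounds**

F1 | step 4 | racemic 8-[1-(4-hydroxy-3,5-dimethoxyphenyl)ethyl]isorhamnetin 3,5,4'-triacetate | COc1cc(-c2oc3c(C(C)c4cc(OC)c(O)c(OC)c4)c(O)cc(OC(C)=O)c3c(=O)c2OC(C)=O)ccc1OC(C)=O
F2 | step 4 | 8-[(1S)-1-(4-hydroxy-3,5-dimethoxyphenyl)ethyl]isorhamnetin 3,5,4'-triacetate | COc1cc(-c2oc3c([C@@H](C)c4cc(OC)c(O)c(OC)c4)c(O)cc(OC(C)=O)c3c(=O)c2OC(C)=O)ccc1OC(C)=O
F3 | step 2 | 7-O-benzylisorhamnetin | COc1cc(-c2oc3cc(OCc4ccccc4)cc(O)c3c(=O)c2O)ccc1O
F4 | step 2 | 7-O-benzylisorhamnetin 3,5,4'-triacetate | COc1cc(-c2oc3cc(OCc4ccccc4)cc(OC(C)=O)c3c(=O)c2OC(C)=O)ccc1OC(C)=O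
F0 | step 5 | none | none
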